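**Retrosynthetic overview**
1. Garcinoic acid ⇒ open-chain hydroquinone acid by breaking O1–C2. The pyran ring is closed in the last step by an enantioselective, proton-triggered addition of the ortho phenol to the 2'E alkene. This is a chemical copy of tocopherol cyclase and sets C2 (R), the only stereocentre.
2. Hydroquinone acid ⇒ benzoquinone acid ⇒ geranylgeranyl(methyl)benzoquinone. The terminal E-CH3 is taken to CH2OH and then CO2H (a copy of omega-oxidation) while the arene is parked as the oxidation-proof quinone, so no protecting groups are needed.
3. Quinone ⇒ 2-methyl-6-geranylgeranylphenol by aerobic para-oxygenation.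
4. Phenol ⇒ o-cresol + all-E-geranylgeraniol. The aryl C6–C1' bond comes from an ortho-selective C-allylation (a copy of aromatic prenyl transfer).
5. Ring order: the benzene ring is bought and the pyran ring is formed last, so there is one ring-forming step.

Assumption: all-E-geranylgeraniol (annatto-derived, sold in bulk) counts as a cheap commercial material, and making the chiral acid catalyst from BINOL is not counted as a step.

**Step 1**
Reactants: 1 o-cresol (2-methylphenol); 2 all-E-geranylgeraniol
Product: 3 2-methyl-6-[(2E,6E,10E)-3,7,11,15-tetramethylhexadeca-2,6,10,14-tetraen-1-yl]phenol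
Conditions: 1 (3 equiv), acidic Al2O3 (2 g per mmol of 2), ClCH2CH2Cl, reflux, 24 h
Reagents that add atoms: none
Why: In this surface-templated Friedel–Crafts-type ortho-C-allylation, phenol and allylic alcohol are co-adsorbed on the acidic alumina, so the allyl cation equivalent reaches only the one free ortho carbon (C6), at its primary terminus and with the 2E geometry kept; no stereocentre is formed.

**Step 2**
Reactants: 3 2-methyl-6-geranylgeranylphenol
Product: 4 2-methyl-6-[(2E,6E,10E)-3,7,11,15-tetramethylhexadeca-2,6,10,14-tetraen-1-yl]-1,4-benzoquinone
Conditions: Co(salen) (10 mol %), O2 (1 atm), DMF, 25 °C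
Reagents that add atoms: dioxygen, O=O
Why: Co(salen)-catalysed aerobic para-oxygenation of a 2,6-dialkylphenol (phenoxyl radical, O2 capture at C4, loss of water) is a standard route to 2,6-dialkyl-1,4-benzoquinones and leaves isolated trisubstituted alkenes untouched.

**Step 3**
Reactants: 4 geranylgeranyl(methyl)benzoquinone
Product: 5 2-[(2E,6E,10E,14E)-16-hydroxy-3,7,11,15-tetramethylhexadeca-2,6,10,14-tetraen-1-yl]-6-methyl-1,4-benzoquinone
Conditions: SeO2 (0.3 equiv), t-BuOOH (5.5 M in decane, 3 equiv), salicylic acid (0.1 equiv), CH2Cl2, 0 → 25 °C, stopped at about 60% conversion, 4 recycled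
Reagents that add atoms: tert-butyl hydroperoxide, CC(C)(C)OO (terminal oxygen source, relayed through selenium dioxide, O=[Se]=O)
Why: The Sharpless-modified Riley allylic oxidation (ene reaction, then [2,3]-sigmatropic shift) prefers the sterically most open gem-dimethyl terminus and, through its envelope transition state, gives only the E-allylic alcohol, while the quinone is inert to non-basic hydroperoxide and inductively deactivates the 2' alkene.

**Step 4**
Reactants: 5 omega-hydroxy quinone
Product: 7 (2E,6E,10E,14E)-2,6,10,14-tetramethyl-16-(5-methyl-3,6-dioxocyclohexa-1,4-dien-1-yl)hexadeca-2,6,10,14-tetraenoic acid, via enal quinone 6 (not isolated)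
Conditions: TEMPO (0.1 equiv), PhI(OAc)2 (1.1 equiv), CH2Cl2, 25 °C; then t-BuOH/H2O, 2-methyl-2-butene (20 equiv), NaH2PO4, NaClO2, 0 → 25 °C
Reagents that add atoms: sodium chlorite, [Na+].[O-]Cl=O
Why: Oxoammonium (TEMPO) oxidation of the allylic alcohol followed in the same flask by Pinnick oxidation gives the E-enoic acid without touching the alkene geometry, because the quinone is already fully oxidised and 2-methyl-2-butene traps the hypochlorous acid before it reaches the chain alkenes.

**Step 5**
Reactants: 7 quinone acid
Product: 8 (2E,6E,10E,14E)-16-(2,5-dihydroxy-3-methylphenyl)-2,6,10,14-tetramethylhexadeca-2,6,10,14-tetraenoic acid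
Conditions: Na2S2O4 (aq, excess), EtOAc, 25 °C, Ar; dried azeotropically with toluene and used at once
Reagents that add atoms: none
Why: Dithionite reduction of a benzoquinone to its hydroquinone is instantaneous at room temperature and does not reduce the enoic acid or the isolated alkenes.

**Step 6**
Reactants: 8 open-chain hydroquinone acid
Product: 9 (R)-garcinoic acid, that is (2E,6E,10E)-13-[(2R)-6-hydroxy-2,8-dimethyl-3,4-dihydro-2H-chromen-2-yl]-2,6,10-trimethyltrideca-2,6,10-trienoic acid
Conditions: (S,S)-IDPi (confined imidodiphosphorimidate Brønsted acid from two (S)-BINOL units, 3,3'-bis(9,9-dimethylfluoren-2-yl), N-triflyl core; 5 mol %), toluene/cyclohexane 1:1, 0.05 M, 25 °C (40 °C if slow), Ar, dark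
Reagents that add atoms: none
Why: Proposed new method: a strong, confined chiral Brønsted acid takes the role of tocopherol cyclase, delivering its proton to C2' (chain carbons counted from the ring) of the 2'E alkene while the ortho phenol oxygen, hydrogen-bonded to the chiral counter-anion, adds anti to the Re face of C3' in a concerted, asynchronous Markovnikov 6-endo hydroalkoxylation, so C2 is set as R by the catalyst pocket (the mirror-image catalyst is used if a test run shows the opposite sense); the 6' and 10' alkenes lack an internal nucleophile and would need a free tertiary cation in a non-polar medium, the 14' alkene is switched off by the carboxyl group, and the para OH cannot reach the chain; the closest known reaction types are the achiral-acid chromanol closure of polyprenylhydroquinones used for tocopherols and tocotrienols, and IDPi-catalysed asymmetric intramolecular hydroalkoxylation and hydrolactonisation of unactivated alkenes.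

**Compound list**
1 | o-cresol (2-methylphenol) | Cc1ccccc1O | starting material
2 | all-E-geranylgeraniol, (2E,6E,10E)-3,7,11,15-tetramethylhexadeca-2,6,10,14-tetraen-1-ol | CC(C)=CCC/C(C)=C/CC/C(C)=C/CC/C(C)=C/CO | starting material
3 | 2-methyl-6-[(2E,6E,10E)-geranylgeranyl]phenol | CC(C)=CCC/C(C)=C/CC/C(C)=C/CC/C(C)=C/Cc1cccc(C)c1O | intermediate
4 | 2-methyl-6-[(2E,6E,10E)-geranylgeranyl]-1,4-benzoquinone | CC(C)=CCC/C(C)=C/CC/C(C)=C/CC/C(C)=C/CC1=CC(=O)C=C(C)C1=O | intermediate
5 | 2-[(2E,6E,10E,14E)-16-hydroxygeranylgeranyl]-6-methyl-1,4-benzoquinone | OC/C(C)=C/CC/C(C)=C/CC/C(C)=C/CC/C(C)=C/CC1=CC(=O)C=C(C)C1=O | intermediate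
6 | enal quinone, (2E,6E,10E,14E)-2,6,10,14-tetramethyl-16-(5-methyl-3,6-dioxocyclohexa-1,4-dien-1-yl)hexadeca-2,6,10,14-tetraenal | O=C/C(C)=C/CC/C(C)=C/CC/C(C)=C/CC/C(C)=C/CC1=CC(=O)C=C(C)C1=O | intermediate (not isolated)
7 | quinone acid, (2E,6E,10E,14E)-2,6,10,14-tetramethyl-16-(5-methyl-3,6-dioxocyclohexa-1,4-dien-1-yl)hexadeca-2,6,10,14-tetraenoic acid | OC(=O)/C(C)=C/CC/C(C)=C/CC/C(C)=C/CC/C(C)=C/CC1=CC(=O)C=C(C)C1=O | intermediate
8 | hydroquinone acid, (2E,6E,10E,14E)-16-(2,5-dihydroxy-3-methylphenyl)-2,6,10,14-tetramethylhexadeca-2,6,10,14-tetraenoic acid | OC(=O)/C(C)=C/CC/C(C)=C/CC/C(C)=C/CC/C(C)=C/Cc1cc(O)cc(C)c1O | intermediate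
9 | (R)-garcinoic acid | C/C(=C\CC/C(C)=C/CC[C@]1(C)CCc2cc(O)cc(C)c2O1)CC/C=C(\C)C(=O)O | target

**Total step count:** 6. **Longest linear sequence:** 6.

**Origin of the stereochemistry:** The 3'E and 7'E alkenes of 9 come unchanged from 2, the 11'E alkene from step 3, and C2 (R) from step 6.

**Three steps most likely to fail**

Step 6 is the enantioselective ring closure. The risks are low ee, slow turnover because the acid and hydroquinone groups bind the catalyst, and cation-olefin side cyclisation. The fallback replaces catalyst control by resolution; it sets out from 8 and comes back at 9. Compound 8 is closed with an achiral acid (p-TsOH·H2O, 5 mol %, toluene, 25 °C, Ar), the long-established chromanol closure, to give racemic garcinoic acid F1. The enantiomers are separated by preparative supercritical-fluid chromatography on a cellulose tris(3,5-dimethylphenylcarbamate) phase. The R enantiomer is 9, assigned by rotation and CD against natural material, and (S)-garcinoic acid F2 is set aside. The maximum yield is 50%.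

Step 3 is the terminal allylic oxidation. The risks are attack at internal allylic CH2 groups, over-oxidation and poor mass recovery. The fallback replaces C–H oxidation by olefin cross-metathesis; it sets out from 4 and comes back at 6. Compound 4 and methacrolein (10 equiv) are treated with the second-generation Hoveyda–Grubbs catalyst, RuCl2(SIMes)(=CH-C6H4-2-OiPr) (5 mol %), in CH2Cl2 at 40 °C with venting. The isopropylidene end is the least hindered trisubstituted alkene and is exchanged for the thermodynamically preferred E-2-methylpropenal end. Benzoquinones are tolerated by ruthenium carbenes. The run is stopped at partial conversion so that chain-shortened products from the internal alkenes stay minor and separable. Compound 6 is isolated here and then needs only the NaClO2 half of step 4. New compounds: none F0.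

Step 1 is the ortho-allylation on alumina. The risks are low conversion with the weakly nucleophilic cresol, cyclisation of the polyene, and premature racemic chroman formation on the acidic surface. The fallback replaces acid-mediated allylation by basic SN2 C-alkylation of a phenoxide; it sets out from 1 and 2 and comes back at 3. Compound 2 is converted with PBr3 (0.4 equiv, Et2O, 0 °C) into (2E,6E,10E)-geranylgeranyl bromide F3. Compound 1 is deprotonated with NaH in toluene to give sodium 2-methylphenoxide F4. The two are combined in toluene at 25 °C, where the tight ion pair in the non-polar medium shields oxygen and directs alkylation to the free ortho carbon with the E geometry retained. The O-allyl ether by-product is removed by chromatography.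

**Further compounds**
F1 | step 6 | racemic garcinoic acid | C/C(=C\CC/C(C)=C/CCC1(C)CCc2cc(O)cc(C)c2O1)CC/C=C(\C)C(=O)O
F2 | step 6 | (S)-garcinoic acid | C/C(=C\CC/C(C)=C/CC[C@@]1(C)CCc2cc(O)cc(C)c2O1)CC/C=C(\C)C(=O)O
F0 | step 3 | none | none
F3 | step 1 | (2E,6E,10E)-geranylgeranyl bromide | CC(C)=CCC/C(C)=C/CC/C(C)=C/CC/C(C)=C/CBr
F4 | step 1 | sodium 2-methylphenoxide | Cc1ccccc1[O-].[Na+]
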